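**Plan**

1. Retrosynthesis: the C15 ester and the silyl groups go first. The lactone O–C8 bond is then exchanged for a C8–C12 bond (Baeyer–Villiger retron), giving a trans-fused 2-methylidenecyclobutanone. Its bonds C11–C12 and C7–C8 are cut together as an intramolecular ketene–allene [2+2], which also opens the ten-membered ring; the ketene comes from an α-diazoketone.
2. Enabling feature: in the lactone ring O–C12(=O)–C11(=C13H2)–C7–C8, the carbons C12, C11, C7 and C8 form a four-membered ring once O is left out. C12=C8 is then a ketene and C7=C11=C13H2 a terminal allene whose proximal π bond delivers the exocyclic methylene.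
3. Forward ring order: open chain → cyclobutanone and ten-membered carbocycle in one operation → ring expansion of the four-membered ketone to the γ-lactone → C15 ester.
4. Chain assembly: C4=C5 by copper-catalysed carbomagnesiation of propargyl alcohol with in-flask propargylation; allene by Crabbé homologation; C1=C10 by a Wittig reaction; C8 from diazomethane.
5. Stereochemistry: C4=C5 geometry from the magnesium chelate, C1=C10 from the E-selective stabilised ylide. C7 and C8 are both formed in the cycloaddition, which gives a racemate; trans fusion is expected after equilibration at the enolisable C8. The absolute configuration comes from a catalytic asymmetric Baeyer–Villiger oxidation run as a kinetic resolution, with migration of C8 under retention.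

Key step: step 12

Remark: locants C1–C15 in the text are germacranolide locants: lactone C12(=O)–O–C8, C11=C13H2, ring fusion C7/C8, C14 = CH2OAc on C10, C15 = CH2O-acyl on C4.

**Route**

Step 1
Reactants: 1 2-(2-bromoethyl)-1,3-dioxolane; 2 prop-2-yn-1-ol; 3 3-bromo-1-(trimethylsilyl)prop-1-yne
Product: 6 (2Z)-2-[2-(1,3-dioxolan-2-yl)ethyl]-6-(trimethylsilyl)hex-2-en-5-yn-1-ol, via Grignard reagent 4 (not isolated), via magnesium chelate 5 (not isolated)
Conditions: Mg, THF, 25 °C; then 2 (4 in 2.3-fold excess), CuI (10 mol %), THF, −10 °C → rt; then 3, 0 °C → rt; aq. NH4Cl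
Reagents that add atoms: none
Why: Copper-catalysed anti-carbomagnesiation of propargyl alcohol puts the alkyl group on C4 and magnesium on C5 inside a five-membered alkoxide chelate, and copper-mediated SN2 alkylation of that alkenyl–metal bond with retention should fix the CH2OH group cis to the new propargylic CH2.

Step 2
Reactants: 6 (2Z)-2-[2-(1,3-dioxolan-2-yl)ethyl]-6-(trimethylsilyl)hex-2-en-5-yn-1-ol
Product: 7 tert-butyl({(2Z)-2-[2-(1,3-dioxolan-2-yl)ethyl]-6-(trimethylsilyl)hex-2-en-5-yn-1-yl}oxy)diphenylsilane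
Conditions: TBDPSCl, imidazole, DMF, 0 °C → rt
Reagents that add atoms: tert-butyl(chloro)diphenylsilane, CC(C)(C)[Si](Cl)(c1ccccc1)c1ccccc1
Why: Silylation of a primary allylic alcohol gives an ether that should survive the later base, acid, hydride and Lewis acid steps.

Step 3
Reactants: 7 tert-butyl({(2Z)-2-[2-(1,3-dioxolan-2-yl)ethyl]-6-(trimethylsilyl)hex-2-en-5-yn-1-yl}oxy)diphenylsilane
Product: 8 tert-butyl({(2Z)-2-[2-(1,3-dioxolan-2-yl)ethyl]hex-2-en-5-yn-1-yl}oxy)diphenylsilane
Conditions: K2CO3, MeOH, rt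
Reagents that add atoms: none
Why: Methoxide-induced protiodesilylation of an alkynylsilane leaves the silyl ether and the acetal untouched.

Step 4
Reactants: 8 tert-butyl({(2Z)-2-[2-(1,3-dioxolan-2-yl)ethyl]hex-2-en-5-yn-1-yl}oxy)diphenylsilane
Product: 10 tert-butyl({(2Z)-2-[2-(1,3-dioxolan-2-yl)ethyl]hepta-2,5,6-trien-1-yl}oxy)diphenylsilane, via propargylic amine 9 (not isolated)
Conditions: (CH2O)n, CuI (0.5 equiv), Cy2NH, 1,4-dioxane, reflux
Reagents that add atoms: paraformaldehyde (as formaldehyde), C=O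
Why: Crabbé homologation: the copper acetylide gives a Mannich base with formaldehyde and the amine, and its retro-imino-ene hydrogen shift delivers the terminal allene C7H=C11=C13H2.

Step 5
Reactants: 10 tert-butyl({(2Z)-2-[2-(1,3-dioxolan-2-yl)ethyl]hepta-2,5,6-trien-1-yl}oxy)diphenylsilane
Product: 11 (4Z)-4-({[tert-butyl(diphenyl)silyl]oxy}methyl)nona-4,7,8-trienal
Conditions: PPTS (cat.), acetone/H2O, 60 °C
Reagents that add atoms: water, O
Why: Mild acid-catalysed acetal hydrolysis (transacetalisation to acetone) should free the C1 aldehyde without touching the silyl ether or the allene.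

Step 6
Reactants: 12 ethyl (triphenyl-λ5-phosphanylidene)acetate; 13 tert-butyl bromoacetate
Product: 15 4-tert-butyl 1-ethyl 2-(triphenyl-λ5-phosphanylidene)butanedioate, via phosphonium bromide 14 (not isolated)
Conditions: 12 (2 equiv), EtOAc, 70 °C; filtration
Reagents that add atoms: none
Why: C-Alkylation of a stabilised ylide by an α-bromo ester followed by transylidation with the second equivalent of 12 gives the α-substituted stabilised ylide.

Step 7
Reactants: 11 (4Z)-4-({[tert-butyl(diphenyl)silyl]oxy}methyl)nona-4,7,8-trienal; 15 4-tert-butyl 1-ethyl 2-(triphenyl-λ5-phosphanylidene)butanedioate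
Product: 16 4-tert-butyl 1-ethyl (2E)-2-[(4Z)-4-({[tert-butyl(diphenyl)silyl]oxy}methyl)nona-4,7,8-trien-1-ylidene]butanedioate
Conditions: PhMe, 90 °C
Reagents that add atoms: none
Why: A Wittig reaction of an α-branched stabilised ylide with an unhindered aldehyde should place the ester (C14) trans to the chain, which is the C1=C10 geometry of the target.

Step 8
Reactants: 16 4-tert-butyl 1-ethyl (2E)-2-[(4Z)-4-({[tert-butyl(diphenyl)silyl]oxy}methyl)nona-4,7,8-trien-1-ylidene]butanedioate
Product: 17 tert-butyl (3E,7Z)-7-({[tert-butyl(diphenyl)silyl]oxy}methyl)-3-(hydroxymethyl)dodeca-3,7,10,11-tetraenoate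
Conditions: DIBAL-H (2.2 equiv), CH2Cl2, −78 °C; Rochelle salt, cold
Reagents that add atoms: none
Why: 1,2-Reduction of an ester by DIBAL-H should be faster at the unhindered ethyl enoate than at the tert-butyl ester; cold work-up and direct use in step 9 forestall lactonisation of the γ-hydroxy ester.

Step 9
Reactants: 17 tert-butyl (3E,7Z)-7-({[tert-butyl(diphenyl)silyl]oxy}methyl)-3-(hydroxymethyl)dodeca-3,7,10,11-tetraenoate
Product: 18 tert-butyl (3E,7Z)-3-(acetoxymethyl)-7-({[tert-butyl(diphenyl)silyl]oxy}methyl)dodeca-3,7,10,11-tetraenoate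
Conditions: Ac2O, pyridine, DMAP (cat.), CH2Cl2, 0 °C
Reagents that add atoms: acetic anhydride, CC(=O)OC(C)=O
Why: DMAP-catalysed acetylation installs the C14 acetate of the target at a stage where no other free hydroxyl is present.

Step 10
Reactants: 18 tert-butyl (3E,7Z)-3-(acetoxymethyl)-7-({[tert-butyl(diphenyl)silyl]oxy}methyl)dodeca-3,7,10,11-tetraenoate
Product: 20 (3E,7Z)-3-(acetoxymethyl)-7-({[tert-butyl(diphenyl)silyl]oxy}methyl)dodeca-3,7,10,11-tetraenoic acid, via silyl ester 19 (not isolated)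
Conditions: TMSOTf, 2,6-lutidine, CH2Cl2, 0 °C; then H2O
Reagents that add atoms: none
Why: Silyl-triflate-mediated cleavage of a tert-butyl ester (loss of isobutene, then hydrolysis of the silyl ester) is buffered and should spare the acetate, the silyl ether and the allene.

Step 11
Reactants: 20 (3E,7Z)-3-(acetoxymethyl)-7-({[tert-butyl(diphenyl)silyl]oxy}methyl)dodeca-3,7,10,11-tetraenoic acid
Product: 22 (2E,6Z)-6-({[tert-butyl(diphenyl)silyl]oxy}methyl)-2-(3-diazo-2-oxopropyl)undeca-2,6,9,10-tetraen-1-yl acetate, via mixed anhydride 21 (not isolated)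
Conditions: i-BuOCOCl, N-methylmorpholine, THF, −15 °C; then CH2N2, Et2O, 0 °C
Reagents that add atoms: diazomethane, C=[N+]=[N-]
Why: Acylation of diazomethane by a mixed carbonic anhydride (the first stage of an Arndt–Eistert sequence) introduces C8 under conditions too mild to isomerise the β,γ-unsaturated acid.

Step 12
Reactants: 22 (2E,6Z)-6-({[tert-butyl(diphenyl)silyl]oxy}methyl)-2-(3-diazo-2-oxopropyl)undeca-2,6,9,10-tetraen-1-yl acetate
Product: 24 rac-[(1S,3Z,7E,10S)-4-({[tert-butyl(diphenyl)silyl]oxy}methyl)-12-methylidene-11-oxobicyclo[8.2.0]dodeca-3,7-dien-8-yl]methyl acetate (trans-fused), via ketene 23 (not isolated)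
Conditions: hν (365 nm), PhMe (1 mM), 25 °C; then 90 °C; then Et3N (cat.), 25 °C
Reagents that add atoms: none
Why: Proposed new method: irradiation expels N2 and the C9 alkyl group shifts from C12 to C8 (Wolff rearrangement) to give aldoketene 23 free of base and nucleophile, whose C12=C8 π bond then adds thermally, in a concerted but asynchronous [π2s+π2a] cycloaddition, across the internal C7=C11 π bond of the terminal allene, the electrophilic ketene carbon C12 bonding to the central allene carbon C11 and C8 to C7. The closest known reaction type is the intramolecular ketene–allene [2+2] cycloaddition, also with Wolff-generated ketenes, which gives 2-methylidenecyclobutanones fused to five- and six-membered rings; the new element is the eight-atom tether, so that the same event closes a ten-membered carbocycle. The cyclobutanone is closed by the [2+2] itself (both new bonds) and the cyclodecadiene by 10-exo attack of C8 on the proximal allene carbon C7 within that cycloaddition, helped by the two trisubstituted alkenes that pre-fold the chain. C7 and C8 are both created here: addition is suprafacial on the allene, C8 is α to the ketone and therefore epimerisable, and the closing amine treatment is expected to leave the thermodynamically preferred trans fusion (as in caryophyllene-type bicyclo[n.2.0] systems with an E-alkene in the large ring); the product is racemic and the absolute configuration is set in step 13. The step needs periselectivity for C7=C11 over the terminal C11=C13 bond, over the C4=C5 alkene and over ketene dimerisation: the internal allene bond is the more substituted one and places the developing positive charge on secondary C7, the C10=C1 alkene is too close to C8 for any [2+2], C4=C5 is a poorer ketenophile that would need a seven-membered ring, and photochemical release at 1 mM without amine keeps the ketene too dilute to dimerise.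

Step 13
Reactants: 24 rac-[(1S,3Z,7E,10S)-4-({[tert-butyl(diphenyl)silyl]oxy}methyl)-12-methylidene-11-oxobicyclo[8.2.0]dodeca-3,7-dien-8-yl]methyl acetate
Product: 25 [(3aR,5Z,9E,11aS)-6-({[tert-butyl(diphenyl)silyl]oxy}methyl)-3-methylidene-2-oxo-2,3,3a,4,7,8,11,11a-octahydrocyclodeca[b]furan-10-yl]methyl acetate
Conditions: 30 % aq. H2O2 (0.6 equiv), chiral phosphoric acid (TRIP type, 10 mol %, antipode chosen by screening), CHCl3, −40 °C, stopped near half conversion; the unreacted (1R,10R)-ketone is separated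
Reagents that add atoms: hydrogen peroxide, OO
Why: Baeyer–Villiger oxidation driven by release of cyclobutanone strain, in which the sp3 carbon C8 migrates with retention in preference to the sp2 carbon C11 so that O enters between C12 and C8; run as a catalytic asymmetric Baeyer–Villiger kinetic resolution of a racemic cyclobutanone, it should oxidise only the (1S,10S) enantiomer, and the peracid-free, weakly acidic medium should leave the trisubstituted alkenes and the enone C=C alone.

Step 14
Reactants: 25 [(3aR,5Z,9E,11aS)-6-({[tert-butyl(diphenyl)silyl]oxy}methyl)-3-methylidene-2-oxo-2,3,3a,4,7,8,11,11a-octahydrocyclodeca[b]furan-10-yl]methyl acetate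
Product: 26 [(3aR,5Z,9E,11aS)-6-(hydroxymethyl)-3-methylidene-2-oxo-2,3,3a,4,7,8,11,11a-octahydrocyclodeca[b]furan-10-yl]methyl acetate
Conditions: HF·pyridine, pyridine/THF, 0 °C → rt
Reagents that add atoms: none
Why: Buffered fluoride desilylation is non-basic, so the acetate and the α-methylene lactone (a Michael acceptor) should be spared.

Step 15
Reactants: 27 ethyl 2-(hydroxymethyl)prop-2-enoate
Product: 28 ethyl 2-({[tert-butyl(dimethyl)silyl]oxy}methyl)prop-2-enoate
Conditions: TBSCl, imidazole, DMF, 0 °C → rt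
Reagents that add atoms: tert-butyl(chloro)dimethylsilane, CC(C)(C)[Si](C)(C)Cl
Why: Silylation masks the side-chain hydroxyl so that the acid can later be coupled without self-condensation.

Step 16
Reactants: 28 ethyl 2-({[tert-butyl(dimethyl)silyl]oxy}methyl)prop-2-enoate
Product: 29 2-({[tert-butyl(dimethyl)silyl]oxy}methyl)prop-2-enoic acid
Conditions: LiOH·H2O, THF/H2O, 0 °C; then aq. HCl to pH 4
Reagents that add atoms: lithium hydroxide, [Li+].[OH-]
Why: Saponification of the ethyl ester at 0 °C should leave the silyl ether in place.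

Step 17
Reactants: 26 [(3aR,5Z,9E,11aS)-6-(hydroxymethyl)-3-methylidene-2-oxo-2,3,3a,4,7,8,11,11a-octahydrocyclodeca[b]furan-10-yl]methyl acetate; 29 2-({[tert-butyl(dimethyl)silyl]oxy}methyl)prop-2-enoic acid
Product: 30 [(3aR,5Z,9E,11aS)-10-(acetoxymethyl)-3-methylidene-2-oxo-2,3,3a,4,7,8,11,11a-octahydrocyclodeca[b]furan-6-yl]methyl 2-({[tert-butyl(dimethyl)silyl]oxy}methyl)prop-2-enoate
Conditions: EDC·HCl, DMAP, CH2Cl2, 0 °C → rt
Reagents that add atoms: none
Why: Steglich esterification acylates the only free hydroxyl (C15–OH) under neutral conditions.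

Step 18
Reactants: 30 [(3aR,5Z,9E,11aS)-10-(acetoxymethyl)-3-methylidene-2-oxo-2,3,3a,4,7,8,11,11a-octahydrocyclodeca[b]furan-6-yl]methyl 2-({[tert-butyl(dimethyl)silyl]oxy}methyl)prop-2-enoate
Product: 31 [(3aR,5Z,9E,11aS)-10-(acetoxymethyl)-3-methylidene-2-oxo-2,3,3a,4,7,8,11,11a-octahydrocyclodeca[b]furan-6-yl]methyl 2-(hydroxymethyl)prop-2-enoate (CNP0126545.1)
Conditions: HF·pyridine, pyridine/THF, 0 °C
Reagents that add atoms: none
Why: Fluoride desilylation under buffered conditions frees the primary hydroxyl without acyl migration or attack on the two acrylate-type acceptors.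

**Compound list**

1 | 2-(2-bromoethyl)-1,3-dioxolane | BrCCC1OCCO1 | starting material
2 | prop-2-yn-1-ol | OCC#C | starting material
3 | 3-bromo-1-(trimethylsilyl)prop-1-yne | C[Si](C)(C)C#CCBr | starting material
4 | [2-(1,3-dioxolan-2-yl)ethyl]magnesium bromide | Br[Mg]CCC1OCCO1 | intermediate
5 | cyclic (Z)-alkenylmagnesium alkoxide from 2 and 4 (4-[2-(1,3-dioxolan-2-yl)ethyl]-2,5-dihydro-1,2-oxamagnesole) | [Mg]1OCC(CCC2OCCO2)=C1 | intermediate
6 | (2Z)-2-[2-(1,3-dioxolan-2-yl)ethyl]-6-(trimethylsilyl)hex-2-en-5-yn-1-ol | OC/C(CCC1OCCO1)=C\CC#C[Si](C)(C)C | intermediate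
7 | tert-butyl({(2Z)-2-[2-(1,3-dioxolan-2-yl)ethyl]-6-(trimethylsilyl)hex-2-en-5-yn-1-yl}oxy)diphenylsilane | CC(C)(C)[Si](c1ccccc1)(c1ccccc1)OC/C(CCC1OCCO1)=C\CC#C[Si](C)(C)C | intermediate
8 | tert-butyl({(2Z)-2-[2-(1,3-dioxolan-2-yl)ethyl]hex-2-en-5-yn-1-yl}oxy)diphenylsilane | CC(C)(C)[Si](c1ccccc1)(c1ccccc1)OC/C(CCC1OCCO1)=C\CC#C | intermediate
9 | N-cyclohexyl-N-[(5Z)-6-({[tert-butyl(diphenyl)silyl]oxy}methyl)-8-(1,3-dioxolan-2-yl)oct-5-en-2-yn-1-yl]cyclohexanamine | CC(C)(C)[Si](c1ccccc1)(c1ccccc1)OC/C(CCC1OCCO1)=C\CC#CCN(C1CCCCC1)C1CCCCC1 | intermediate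
10 | tert-butyl({(2Z)-2-[2-(1,3-dioxolan-2-yl)ethyl]hepta-2,5,6-trien-1-yl}oxy)diphenylsilane | CC(C)(C)[Si](c1ccccc1)(c1ccccc1)OC/C(CCC1OCCO1)=C\CC=C=C | intermediate
11 | (4Z)-4-({[tert-butyl(diphenyl)silyl]oxy}methyl)nona-4,7,8-trienal | CC(C)(C)[Si](c1ccccc1)(c1ccccc1)OC/C(CCC=O)=C\CC=C=C | intermediate
12 | ethyl (triphenyl-λ5-phosphanylidene)acetate | CCOC(=O)C=P(c1ccccc1)(c1ccccc1)c1ccccc1 | starting material
13 | tert-butyl bromoacetate | CC(C)(C)OC(=O)CBr | starting material
14 | (4-tert-butoxy-1-ethoxy-1,4-dioxobutan-2-yl)triphenylphosphonium bromide | CCOC(=O)C(CC(=O)OC(C)(C)C)[P+](c1ccccc1)(c1ccccc1)c1ccccc1.[Br-] | intermediate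
15 | 4-tert-butyl 1-ethyl 2-(triphenyl-λ5-phosphanylidene)butanedioate | CCOC(=O)C(CC(=O)OC(C)(C)C)=P(c1ccccc1)(c1ccccc1)c1ccccc1 | intermediate
16 | 4-tert-butyl 1-ethyl (2E)-2-[(4Z)-4-({[tert-butyl(diphenyl)silyl]oxy}methyl)nona-4,7,8-trien-1-ylidene]butanedioate | CC(C)(C)[Si](c1ccccc1)(c1ccccc1)OC/C(CC/C=C(/C(=O)OCC)CC(=O)OC(C)(C)C)=C\CC=C=C | intermediate
17 | tert-butyl (3E,7Z)-7-({[tert-butyl(diphenyl)silyl]oxy}methyl)-3-(hydroxymethyl)dodeca-3,7,10,11-tetraenoate | CC(C)(C)[Si](c1ccccc1)(c1ccccc1)OC/C(CC/C=C(/CO)CC(=O)OC(C)(C)C)=C\CC=C=C | intermediate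
18 | tert-butyl (3E,7Z)-3-(acetoxymethyl)-7-({[tert-butyl(diphenyl)silyl]oxy}methyl)dodeca-3,7,10,11-tetraenoate | CC(C)(C)[Si](c1ccccc1)(c1ccccc1)OC/C(CC/C=C(/COC(C)=O)CC(=O)OC(C)(C)C)=C\CC=C=C | intermediate
19 | trimethylsilyl (3E,7Z)-3-(acetoxymethyl)-7-({[tert-butyl(diphenyl)silyl]oxy}methyl)dodeca-3,7,10,11-tetraenoate | CC(C)(C)[Si](c1ccccc1)(c1ccccc1)OC/C(CC/C=C(/COC(C)=O)CC(=O)O[Si](C)(C)C)=C\CC=C=C | intermediate
20 | (3E,7Z)-3-(acetoxymethyl)-7-({[tert-butyl(diphenyl)silyl]oxy}methyl)dodeca-3,7,10,11-tetraenoic acid | CC(C)(C)[Si](c1ccccc1)(c1ccccc1)OC/C(CC/C=C(/COC(C)=O)CC(=O)O)=C\CC=C=C | intermediate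
21 | mixed anhydride of 20 with isobutyl hydrogen carbonate | CC(C)(C)[Si](c1ccccc1)(c1ccccc1)OC/C(CC/C=C(/COC(C)=O)CC(=O)OC(=O)OCC(C)C)=C\CC=C=C | intermediate
22 | (2E,6Z)-6-({[tert-butyl(diphenyl)silyl]oxy}methyl)-2-(3-diazo-2-oxopropyl)undeca-2,6,9,10-tetraen-1-yl acetate | CC(C)(C)[Si](c1ccccc1)(c1ccccc1)OC/C(CC/C=C(/COC(C)=O)CC(=O)C=[N+]=[N-])=C\CC=C=C | intermediate
23 | (2E,6Z)-6-({[tert-butyl(diphenyl)silyl]oxy}methyl)-2-(3-oxoprop-2-en-1-yl)undeca-2,6,9,10-tetraen-1-yl acetate (aldoketene) | CC(C)(C)[Si](c1ccccc1)(c1ccccc1)OC/C(CC/C=C(/COC(C)=O)CC=C=O)=C\CC=C=C | intermediate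
24 | rac-[(1S,3Z,7E,10S)-4-({[tert-butyl(diphenyl)silyl]oxy}methyl)-12-methylidene-11-oxobicyclo[8.2.0]dodeca-3,7-dien-8-yl]methyl acetate (racemate; the SMILES shows the enantiomer that is carried on) | CC(C)(C)[Si](c1ccccc1)(c1ccccc1)OC/C1=C\C[C@@H]2C(=C)C(=O)[C@H]2C/C(COC(C)=O)=C\CC1 | intermediate
25 | [(3aR,5Z,9E,11aS)-6-({[tert-butyl(diphenyl)silyl]oxy}methyl)-3-methylidene-2-oxo-2,3,3a,4,7,8,11,11a-octahydrocyclodeca[b]furan-10-yl]methyl acetate | CC(C)(C)[Si](c1ccccc1)(c1ccccc1)OC/C1=C\C[C@@H]2C(=C)C(=O)O[C@H]2C/C(COC(C)=O)=C\CC1 | intermediate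
26 | [(3aR,5Z,9E,11aS)-6-(hydroxymethyl)-3-methylidene-2-oxo-2,3,3a,4,7,8,11,11a-octahydrocyclodeca[b]furan-10-yl]methyl acetate | OC/C1=C\C[C@@H]2C(=C)C(=O)O[C@H]2C/C(COC(C)=O)=C\CC1 | intermediate
27 | ethyl 2-(hydroxymethyl)prop-2-enoate | C=C(CO)C(=O)OCC | starting material
28 | ethyl 2-({[tert-butyl(dimethyl)silyl]oxy}methyl)prop-2-enoate | C=C(CO[Si](C)(C)C(C)(C)C)C(=O)OCC | intermediate
29 | 2-({[tert-butyl(dimethyl)silyl]oxy}methyl)prop-2-enoic acid | C=C(CO[Si](C)(C)C(C)(C)C)C(=O)O | intermediate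
30 | [(3aR,5Z,9E,11aS)-10-(acetoxymethyl)-3-methylidene-2-oxo-2,3,3a,4,7,8,11,11a-octahydrocyclodeca[b]furan-6-yl]methyl 2-({[tert-butyl(dimethyl)silyl]oxy}methyl)prop-2-enoate | C=C(CO[Si](C)(C)C(C)(C)C)C(=O)OC/C1=C\C[C@@H]2C(=C)C(=O)O[C@H]2C/C(COC(C)=O)=C\CC1 | intermediate
31 | [(3aR,5Z,9E,11aS)-10-(acetoxymethyl)-3-methylidene-2-oxo-2,3,3a,4,7,8,11,11a-octahydrocyclodeca[b]furan-6-yl]methyl 2-(hydroxymethyl)prop-2-enoate | C=C(CO)C(=O)OC/C1=C\C[C@@H]2C(=C)C(=O)O[C@H]2C/C(COC(C)=O)=C\CC1 | target

**Step count**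

Total steps: 18. Longest linear sequence: 15 steps (1–5, 7–14, 17, 18).

**Steps most likely to fail**

1. Step 12 (labelled). The ten-membered ring closure may be too slow, so that bimolecular ketene dimerisation, oligomerisation or capture by traces of water takes over. The ring fusion may also come out cis and resist equilibration at C8.
Fallback, known reactions only, setting out from acid 20 and coming back at lactone 25: the two bonds are made one after the other, and the ring is closed by a Lewis-acid-promoted intramolecular allylstannane–aldehyde addition, a reaction type established for ten- to fourteen-membered carbocycles. Acid 20 would be reduced through its mixed anhydride (i-BuOCOCl, N-methylmorpholine; then NaBH4, H2O) to (2E,6Z)-6-({[tert-butyl(diphenyl)silyl]oxy}methyl)-2-(2-hydroxyethyl)undeca-2,6,9,10-tetraen-1-yl acetate F1. Dess–Martin oxidation would give the aldehyde (2E,6Z)-6-({[tert-butyl(diphenyl)silyl]oxy}methyl)-2-(2-oxoethyl)undeca-2,6,9,10-tetraen-1-yl acetate F2, which carries C8 as the formyl carbon. Palladium-catalysed addition of hexamethylditin across the allene (Pd(PPh3)4, THF) should give the bis-stannane (2E,6Z)-6-({[tert-butyl(diphenyl)silyl]oxy}methyl)-2-(2-oxoethyl)-10,11-bis(trimethylstannyl)undeca-2,6,9-trien-1-yl acetate F3, with allylic tin on C13 and vinylic tin on C11. With BF3·OEt2 at −78 °C under high dilution, SE2′ attack of C7 on the aldehyde should close the ring to the homoallylic alcohol [(1E,5Z)-5-({[tert-butyl(diphenyl)silyl]oxy}methyl)-9-hydroxy-8-[1-(trimethylstannyl)ethenyl]cyclodeca-1,5-dien-1-yl]methyl acetate F4; the 8,9-anti isomer is the one carried on. Iododestannylation (I2, CH2Cl2, 0 °C) would give the vinyl iodide [(1E,5Z)-5-({[tert-butyl(diphenyl)silyl]oxy}methyl)-9-hydroxy-8-(1-iodoethenyl)cyclodeca-1,5-dien-1-yl]methyl acetate F5. Palladium-catalysed carbonylative lactonisation (Pd(PPh3)4, CO, Et3N, MeCN) then forms C11–C12 and the lactone, giving 25. Run this way the material is racemic and is resolved as in the fallback for step 13.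

2. Step 13. The catalyst may not distinguish the two enantiomers of 24 well enough, or conversion may stall; epoxidation of the enone or migration of the vinylic carbon could also intrude.
Fallback, setting out from racemic 24 and coming back at 25: the ketone is oxidised without enantiocontrol (30 % H2O2 in hexafluoroisopropanol, 0 °C) to the racemic lactone, that is 25 together with its enantiomer [(3aS,5Z,9E,11aR)-6-({[tert-butyl(diphenyl)silyl]oxy}methyl)-3-methylidene-2-oxo-2,3,3a,4,7,8,11,11a-octahydrocyclodeca[b]furan-10-yl]methyl acetate F6. The two are separated by preparative SFC on a chiral stationary phase, and 25 goes on into step 14.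

3. Step 8. The hydride may not differentiate the two esters (over-reduction of the tert-butyl ester), or the γ-hydroxy ester may lactonise during work-up.
Fallback, setting out from diester 16 and coming back at alcohol 17: LiOH in THF/H2O should saponify only the ethyl ester, giving (2E,6Z)-2-(2-tert-butoxy-2-oxoethyl)-6-({[tert-butyl(diphenyl)silyl]oxy}methyl)undeca-2,6,9,10-tetraenoic acid F7. Activation as the mixed anhydride (i-BuOCOCl, N-methylmorpholine, −15 °C) and reduction with NaBH4/H2O would give 17, which is acetylated at once.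

Further compounds
F1 | step 12 | (2E,6Z)-6-({[tert-butyl(diphenyl)silyl]oxy}methyl)-2-(2-hydroxyethyl)undeca-2,6,9,10-tetraen-1-yl acetate | CC(C)(C)[Si](c1ccccc1)(c1ccccc1)OC/C(CC/C=C(/COC(C)=O)CCO)=C\CC=C=C
F2 | step 12 | (2E,6Z)-6-({[tert-butyl(diphenyl)silyl]oxy}methyl)-2-(2-oxoethyl)undeca-2,6,9,10-tetraen-1-yl acetate | CC(C)(C)[Si](c1ccccc1)(c1ccccc1)OC/C(CC/C=C(/COC(C)=O)CC=O)=C\CC=C=C
F3 | step 12 | (2E,6Z)-6-({[tert-butyl(diphenyl)silyl]oxy}methyl)-2-(2-oxoethyl)-10,11-bis(trimethylstannyl)undeca-2,6,9-trien-1-yl acetate | CC(C)(C)[Si](c1ccccc1)(c1ccccc1)OC/C(CC/C=C(/COC(C)=O)CC=O)=C\CC=C(C[Sn](C)(C)C)[Sn](C)(C)C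
F4 | step 12 | [(1E,5Z)-5-({[tert-butyl(diphenyl)silyl]oxy}methyl)-9-hydroxy-8-[1-(trimethylstannyl)ethenyl]cyclodeca-1,5-dien-1-yl]methyl acetate (8,9-anti) | CC(C)(C)[Si](c1ccccc1)(c1ccccc1)OC/C1=C\C[C@H](C(=C)[Sn](C)(C)C)[C@@H](O)C/C(COC(C)=O)=C\CC1
F5 | step 12 | [(1E,5Z)-5-({[tert-butyl(diphenyl)silyl]oxy}methyl)-9-hydroxy-8-(1-iodoethenyl)cyclodeca-1,5-dien-1-yl]methyl acetate (8,9-anti) | CC(C)(C)[Si](c1ccccc1)(c1ccccc1)OC/C1=C\C[C@H](C(=C)I)[C@@H](O)C/C(COC(C)=O)=C\CC1
F6 | step 13 | [(3aS,5Z,9E,11aR)-6-({[tert-butyl(diphenyl)silyl]oxy}methyl)-3-methylidene-2-oxo-2,3,3a,4,7,8,11,11a-octahydrocyclodeca[b]furan-10-yl]methyl acetate | CC(C)(C)[Si](c1ccccc1)(c1ccccc1)OC/C1=C\C[C@H]2C(=C)C(=O)O[C@@H]2C/C(COC(C)=O)=C\CC1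
F7 | step 8 | (2E,6Z)-2-(2-tert-butoxy-2-oxoethyl)-6-({[tert-butyl(diphenyl)silyl]oxy}methyl)undeca-2,6,9,10-tetraenoic acid | CC(C)(C)[Si](c1ccccc1)(c1ccccc1)OC/C(CC/C=C(/C(=O)O)CC(=O)OC(C)(C)C)=C\CC=C=C
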